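**Retrosynthetic overview**
- The target comes from the mono-epoxide of a symmetric linear bis-chromene. One Li/NH3 operation opens the epoxide at its benzylic C–O bond (giving the (3R)-chroman-3-ol), cleaves the allylic aryl ether of the other pyran (giving prenyl + phenol) and removes two benzyl ethers.
- The mono-epoxide comes from a symmetry-breaking Jacobsen–Katsuki mono-epoxidation of one of two homotopic 2,2-dimethylchromene olefins. This is the only stereo-determining event.
- The bis-chromene comes from a bis-chromanone by reduction and dehydration. The bibenzyl C–C bond comes from ketone-directed C5–H hydroarylation of 3,4-bis(benzyloxy)styrene.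
- The bis-chromanone comes from 4,6-diacetylresorcinol and two molecules of acetone (double Kabbe annulation). The styrene comes from 3,4-bis(benzyloxy)benzaldehyde (Wittig).
- Ring order: both pyran rings are fused onto the resorcinol arene first, the catechol arene is attached next, one pyran survives as the chromanol and the other is reopened in the last step.

Assumption: 1, 2, 5, the phosphonium salt and the (R,R)-salen manganese chloride complex C36H52ClMnN2O2 of step 5 are bought; the sense of induction in step 5 is taken from the established behaviour of this catalyst with 2,2-dimethylchromenes.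

**Step 1**
Reactants: 1 4,6-diacetylresorcinol (1,1'-(4,6-dihydroxy-1,3-phenylene)diethanone); 2 acetone (two molecules are built in, one per acetyl group)
Product: 4 2,2,8,8-tetramethyl-2,3,7,8-tetrahydropyrano[3,2-g]chromene-4,6-dione (linear bis-chromanone), via bis-enone 3 (not isolated)
Conditions: pyrrolidine (1 equiv), acetone (10 equiv), EtOH, reflux, 24 h
Reagents that add atoms: acetone (second molecule; the same compound as 2), CC(C)=O
Why: Double Kabbe chromanone annulation, in which pyrrolidine-mediated crossed aldol condensation of each of the two aryl methyl ketones with one molecule of acetone gives bis-enone 3 (C10H10O4 + 2 C3H6O → C16H18O4 + 2 H2O) and each ortho-phenol then closes by 6-endo oxa-Michael addition; the fixed 4,6-diacyl pattern allows only the linear tricycle and no stereocentre is formed.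

**Step 2**
Reactants: 5 3,4-bis(benzyloxy)benzaldehyde
Product: 6 1,2-bis(benzyloxy)-4-vinylbenzene (3,4-bis(benzyloxy)styrene)
Conditions: Ph3PCH3Br, KOtBu, THF, 0 °C to rt
Reagents that add atoms: methyltriphenylphosphonium bromide, C[P+](c1ccccc1)(c1ccccc1)c1ccccc1.[Br-]
Why: Wittig methylenation of an aromatic aldehyde with a non-stabilised ylide, to which the benzyl ethers are inert; no stereocentre is formed.

**Step 3**
Reactants: 4 2,2,8,8-tetramethyl-2,3,7,8-tetrahydropyrano[3,2-g]chromene-4,6-dione; 6 1,2-bis(benzyloxy)-4-vinylbenzene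
Product: 7 5-[2-(3,4-bis(benzyloxy)phenyl)ethyl]-2,2,8,8-tetramethyl-2,3,7,8-tetrahydropyrano[3,2-g]chromene-4,6-dione
Conditions: [RuCl2(p-cymene)]2 (2.5 mol%), HCO2Na (30 mol%), P(4-CF3C6H4)3 (15 mol%), 6 (2 equiv), toluene, 140 °C, sealed tube, 20 h
Reagents that add atoms: none
Why: Murai-type ketone-directed ortho C–H alkylation in its anti-Markovnikov styrene variant, where C5–H is the only ortho C–H of 4 and is peri to two coplanar ring carbonyls that can each deliver ruthenium, so styrene insertion gives the linear ArCH2CH2Ar' bond without over-alkylation; no stereocentre is formed.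

**Step 4**
Reactants: 7 5-[2-(3,4-bis(benzyloxy)phenyl)ethyl]-2,2,8,8-tetramethyl-2,3,7,8-tetrahydropyrano[3,2-g]chromene-4,6-dione
Product: 9 5-[2-(3,4-bis(benzyloxy)phenyl)ethyl]-2,2,8,8-tetramethyl-2H,8H-pyrano[3,2-g]chromene (symmetric bis-chromene), via bis-chroman-4-ol 8 (not isolated)
Conditions: NaBH4, THF/MeOH (3:1), 0 °C to rt; then p-TsOH·H2O (slight excess over NaBH4), toluene, 70 °C, THF/MeOH distilled off
Reagents that add atoms: none
Why: Borohydride reduction of both aryl ketones followed by acid-catalysed E1 dehydration of the benzylic alcohols, whose cations are stabilised by an ortho and a para ether oxygen, gives the conjugated bis-chromene; the carbinol stereocentres of 8 are destroyed.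

**Step 5**
Reactants: 9 5-[2-(3,4-bis(benzyloxy)phenyl)ethyl]-2,2,8,8-tetramethyl-2H,8H-pyrano[3,2-g]chromene
Product: 10 (3R,4R)-3,4-epoxy-5-[2-(3,4-bis(benzyloxy)phenyl)ethyl]-2,2,8,8-tetramethyl-3,4-dihydro-2H,8H-pyrano[3,2-g]chromene (cis-fused mono-epoxide)
Conditions: (R,R)-N,N'-bis(3,5-di-tert-butylsalicylidene)-1,2-cyclohexanediaminomanganese chloride (C36H52ClMnN2O2, 4 mol%), 4-phenylpyridine N-oxide (20 mol%), aq. NaOCl (0.6 equiv, pH 11.3), CH2Cl2, 0 °C, to about 55% conversion; column on Et3N-deactivated silica, recovered 9 recycled, 10 used at once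
Reagents that add atoms: sodium hypochlorite, [Na+].[O-]Cl
Why: Jacobsen–Katsuki epoxidation, for which 2,2-dimethylchromenes are the best substrate class; the two olefins of 9 are homotopic so either gives the same mono-epoxide, sub-stoichiometric oxidant limits bis-epoxidation, and the (R,R)-catalyst delivers oxygen to the face that gives the (3R,4R)-epoxide, which fixes C3 of the target.

**Step 6**
Reactants: 10 (3R,4R)-3,4-epoxy-5-[2-(3,4-bis(benzyloxy)phenyl)ethyl]-2,2,8,8-tetramethyl-3,4-dihydro-2H,8H-pyrano[3,2-g]chromene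
Product: 11 (3R)-5-[2-(3,4-dihydroxyphenyl)ethyl]-2,2-dimethyl-6-(3-methylbut-2-en-1-yl)-3,4-dihydro-2H-chromene-3,7-diol (target)
Conditions: Li (14 equiv), NH3(l)/THF, −78 °C, 30 min (10 added to the blue solution); solid NH4Cl, warm to rt under Ar
Reagents that add atoms: none
Why: Dissolving-metal (Birch-type) reductive C–O cleavage done three times by one reagent, in which electron transfer opens the benzylic C4–O bond of the epoxide (C3–O is untouched, so 3R is retained), fragments the allylic aryl ether of the remaining 2,2-dimethylchromene to the ortho-prenyl phenoxide by protonation of the allyl anion at the benzylic carbon, and removes both benzyl ethers, while phenoxide formation protects the arenes from ring reduction.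

**Compound list**
1 | 4,6-diacetylresorcinol (1,1'-(4,6-dihydroxy-1,3-phenylene)diethanone) | CC(=O)c1cc(C(C)=O)c(O)cc1O | starting material
2 | acetone | CC(C)=O | starting material
3 | 1,1'-(4,6-dihydroxy-1,3-phenylene)bis(3-methylbut-2-en-1-one) (bis-enone) | CC(C)=CC(=O)c1cc(C(=O)C=C(C)C)c(O)cc1O | intermediate
4 | 2,2,8,8-tetramethyl-2,3,7,8-tetrahydropyrano[3,2-g]chromene-4,6-dione | CC1(C)CC(=O)c2cc3c(cc2O1)OC(C)(C)CC3=O | intermediate
5 | 3,4-bis(benzyloxy)benzaldehyde | O=Cc1ccc(OCc2ccccc2)c(OCc2ccccc2)c1 | starting material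
6 | 1,2-bis(benzyloxy)-4-vinylbenzene | C=Cc1ccc(OCc2ccccc2)c(OCc2ccccc2)c1 | intermediate
7 | 5-[2-(3,4-bis(benzyloxy)phenyl)ethyl]-2,2,8,8-tetramethyl-2,3,7,8-tetrahydropyrano[3,2-g]chromene-4,6-dione | CC1(C)CC(=O)c2c(CCc3ccc(OCc4ccccc4)c(OCc4ccccc4)c3)c3c(cc2O1)OC(C)(C)CC3=O | intermediate
8 | 5-[2-(3,4-bis(benzyloxy)phenyl)ethyl]-2,2,8,8-tetramethyl-3,4,7,8-tetrahydro-2H,6H-pyrano[3,2-g]chromene-4,6-diol (diastereomer mixture) | CC1(C)CC(O)c2c(CCc3ccc(OCc4ccccc4)c(OCc4ccccc4)c3)c3c(cc2O1)OC(C)(C)CC3O | intermediate
9 | 5-[2-(3,4-bis(benzyloxy)phenyl)ethyl]-2,2,8,8-tetramethyl-2H,8H-pyrano[3,2-g]chromene | CC1(C)C=Cc2c(CCc3ccc(OCc4ccccc4)c(OCc4ccccc4)c3)c3c(cc2O1)OC(C)(C)C=C3 | intermediate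
10 | (3R,4R)-3,4-epoxy-5-[2-(3,4-bis(benzyloxy)phenyl)ethyl]-2,2,8,8-tetramethyl-3,4-dihydro-2H,8H-pyrano[3,2-g]chromene | CC1(C)Oc2cc3OC(C)(C)C=Cc3c(CCc3ccc(OCc4ccccc4)c(OCc4ccccc4)c3)c2[C@H]2O[C@@H]12 | intermediate
11 | (3R)-5-[2-(3,4-dihydroxyphenyl)ethyl]-2,2-dimethyl-6-(3-methylbut-2-en-1-yl)-3,4-dihydro-2H-chromene-3,7-diol | CC(C)=CCc1c(O)cc2c(c1CCc1ccc(O)c(O)c1)C[C@@H](O)C(C)(C)O2 | target

**Totals**
Total steps: 6. Longest linear sequence: 5 (steps 1, 3, 4, 5, 6; step 2 is a one-step branch).

**Steps most likely to fail**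

Step 3 (C–H alkylation between two carbonyls). The C5 position is flanked on both sides, so the ruthenium may be trapped as an O,C,O-chelate, or C–C reductive elimination may be too slow. The fallback sets out from 4 (with 6) and returns at 7. It replaces hydroarylation by a dehydrogenative Heck-type C–H alkenylation at cationic divalent ruthenium: [RuCl2(p-cymene)]2, AgSbF6 and Cu(OAc)2·H2O in 1,2-dichloroethane at 110 °C give (E)-5-[2-(3,4-bis(benzyloxy)phenyl)ethenyl]-2,2,8,8-tetramethyl-2,3,7,8-tetrahydropyrano[3,2-g]chromene-4,6-dione F1. Here C–C formation is a migratory insertion followed by β-hydride elimination, not a reductive elimination. The stilbene double bond of F1 is then hydrogenated with RhCl(PPh3)3 and H2 in benzene/EtOH, which leaves ketones and benzyl ethers intact, to give 7.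

Step 5 (mono-epoxidation). The epoxide has an ether oxygen ortho and para to its benzylic carbon and is therefore very acid-labile. The mono/bis ratio is statistical, and the peri C5 chain may erode face selectivity. The fallback sets out from 9 and returns at 11, and it moves the symmetry-breaking oxidation from a chromene to a prenyl group. Li/NH3 on 9 cleaves both pyrans and both benzyl ethers to the symmetric 4-[2-[3,5-dihydroxy-2,6-bis(3-methylbut-2-en-1-yl)phenyl]ethyl]benzene-1,2-diol F2. TBSCl and imidazole in DMF then give its tetrakis(tert-butyldimethylsilyl) ether F3. Shi epoxidation with the D-fructose-derived ketone (KHSO5 as 2KHSO5·KHSO4·K2SO4, K2CO3, MeCN/dimethoxymethane/aqueous buffer, 0 °C, about 0.6 equiv oxidant) converts one of the two homotopic prenyl groups into the (R)-epoxide, the mono-epoxide tetrasilyl ether F4. Finally Bu4NF buffered with AcOH, then catalytic camphorsulfonic acid in CH2Cl2, frees the phenols and closes the ring by 6-endo attack of the ortho-phenol on the tertiary epoxide carbon. The secondary C–O bond is untouched, so 11 is obtained with 3R.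

Step 6 (triple reductive cleavage). The allyl anion from the chromene may protonate at the wrong terminus and be over-reduced, and the epoxide may suffer base-induced side reactions in the amide-containing medium. The fallback sets out from 10 and returns at 11, and it takes the stereo-defining C–O cleavage out of the electron-transfer step. LiAlH4 in THF at 0 °C opens the epoxide by SN2 attack of hydride at the benzylic C4, which is less hindered than C3 next to the quaternary carbon. This gives the stable, purifiable (3R)-5-[2-(3,4-bis(benzyloxy)phenyl)ethyl]-2,2,8,8-tetramethyl-3,4-dihydro-2H,8H-pyrano[3,2-g]chromen-3-ol F5. The chromene cleavage and debenzylation are then optimised separately on F5 (Li, NH3/THF, −78 °C, NH4Cl quench) to give 11. This second stage is still an electron-transfer cleavage of the chromene; no non-reductive alternative is proposed.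

**Further compounds**
F1 | step 3 | (E)-5-[2-(3,4-bis(benzyloxy)phenyl)ethenyl]-2,2,8,8-tetramethyl-2,3,7,8-tetrahydropyrano[3,2-g]chromene-4,6-dione | CC1(C)CC(=O)c2c(/C=C/c3ccc(OCc4ccccc4)c(OCc4ccccc4)c3)c3c(cc2O1)OC(C)(C)CC3=O
F2 | step 5 | 4-[2-[3,5-dihydroxy-2,6-bis(3-methylbut-2-en-1-yl)phenyl]ethyl]benzene-1,2-diol | CC(C)=CCc1c(O)cc(O)c(CC=C(C)C)c1CCc1ccc(O)c(O)c1
F3 | step 5 | tetrakis(tert-butyldimethylsilyl) ether of F2 | CC(C)=CCc1c(O[Si](C)(C)C(C)(C)C)cc(O[Si](C)(C)C(C)(C)C)c(CC=C(C)C)c1CCc1ccc(O[Si](C)(C)C(C)(C)C)c(O[Si](C)(C)C(C)(C)C)c1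
F4 | step 5 | tetrakis(tert-butyldimethylsilyl) ether of 4-[2-[2-[[(2R)-3,3-dimethyloxiran-2-yl]methyl]-3,5-dihydroxy-6-(3-methylbut-2-en-1-yl)phenyl]ethyl]benzene-1,2-diol | CC1(C)O[C@@H]1Cc1c(O[Si](C)(C)C(C)(C)C)cc(O[Si](C)(C)C(C)(C)C)c(CC=C(C)C)c1CCc1ccc(O[Si](C)(C)C(C)(C)C)c(O[Si](C)(C)C(C)(C)C)c1
F5 | step 6 | (3R)-5-[2-(3,4-bis(benzyloxy)phenyl)ethyl]-2,2,8,8-tetramethyl-3,4-dihydro-2H,8H-pyrano[3,2-g]chromen-3-ol | CC1(C)Oc2cc3OC(C)(C)C=Cc3c(CCc3ccc(OCc4ccccc4)c(OCc4ccccc4)c3)c2C[C@H]1O
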